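**Retrosynthetic overview**

- Feature: ring B (O1, C2, C3, C4, C4a, C8a; chromane numbering) carries its C2 and C3 methyls cis. H3 lies alpha to the C4 ketone, so this is the epimerisable, less stable isomer, and ring B is therefore closed last, under kinetic control.
- The target comes from hydrolysis of an O5 enol lactone (ring C). Ring B comes from the O1–C2 bond, made by quinine-catalysed oxa-Michael addition of the C8a enol to a C4a tigloyl group. Ring C ties up O5, so only O8a can add.
- The C8 quaternary centre comes from an asymmetric palladium-catalysed dearomatising prenylation of an aromatic 6-lavandulyl-8-tigloyl dihydrocoumarin. Lavandulyl halides are homoallylic, not allylic, so this chain is joined by Negishi coupling and not by phenolate alkylation.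
- The tigloyl group goes on before both alkyl groups (Friedel–Crafts), so that it blocks the second nucleophilic ring carbon. The benzylic centre comes from a carbene-catalysed annulation of phloroglucinol with cinnamaldehyde.
- Ring order: A (bought, aromatic), then C (lactone), then A dearomatised, then B closed, then C opened.

Key step: step 10

Numbering: the aromatic intermediates are named as chroman-2-ones. Their O1, C8a, C8, C7, C6, C5, C4a and C4 become O5, C5, C4a, C8a, C8, C7, C6 and the benzylic carbon of the target, whose chromane numbering is used from the dearomatised stage on.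

Assumption: the sense of induction of the triazolium salt (step 1) is fixed in a pilot run, and the equally available mirror-image catalyst is used if the opposite sense is found. Both enantiomers of the diphosphine (step 9) are equally available, and a pilot run fixes the one that gives the drawn configuration.

**Step 1**
Reactants: 1 phloroglucinol; 2 trans-cinnamaldehyde
Product: 3 (4R)-5,7-dihydroxy-4-phenylchroman-2-one
Conditions: 1 (3 equiv), chiral aminoindanol-derived N-mesityl triazolium tetrafluoroborate (10 mol %), i-Pr2NEt (20 mol %), 3,3',5,5'-tetra-tert-butyldiphenoquinone (1.1 equiv), 4 Å MS, THF, rt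
Reagents that add atoms: none
Why: Oxidative N-heterocyclic-carbene catalysis turns 2 into an alpha,beta-unsaturated acyl azolium, the enol-like ring carbon of 1 adds to its beta carbon (formal 3+3 annulation, as known for naphthols and 1,3-dicarbonyl compounds) and the neighbouring hydroxyl lactonises with release of the carbene, so that the shielded face of the chiral azolium should set the benzylic centre as R, while the threefold symmetry of 1 removes any regiochemical question and its excess holds back a second annulation.

**Step 2**
Reactants: 4 tiglic acid
Product: 5 tigloyl chloride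
Conditions: (COCl)2 (1.2 equiv), DMF (cat.), CH2Cl2, 0 °C to rt; distillation
Reagents that add atoms: oxalyl chloride, O=C(Cl)C(=O)Cl
Why: Acid chloride formation through the catalytic chloroiminium salt is mild enough to leave the E alkene unchanged.

**Step 3**
Reactants: 3 (4R)-5,7-dihydroxy-4-phenylchroman-2-one; 5 tigloyl chloride
Product: 6 (4R)-5,7-dihydroxy-8-[(E)-2-methylbut-2-enoyl]-4-phenylchroman-2-one
Conditions: AlCl3 (4 equiv), 5 (1.1 equiv), ClCH2CH2Cl/PhNO2, 0 °C to rt; ice, 1 M HCl; chromatography
Reagents that add atoms: none
Why: Friedel–Crafts acylation should go mainly to C8, which lies para to the free 5-OH whereas C6 lies para to the acylated O1, as is known for the tigloylation of 5,7-dihydroxycoumarins; no stereocentre is formed, and the low temperature limits Lewis-acid closure of the new enone onto the 7-OH.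

**Step 4**
Reactants: 6 8-tigloyl lactone
Product: 7 (4R)-5,7-dihydroxy-6-iodo-8-[(E)-2-methylbut-2-enoyl]-4-phenylchroman-2-one
Conditions: N-iodosuccinimide (1.05 equiv), MeCN, 0 °C, dark
Reagents that add atoms: N-iodosuccinimide, O=C1CCC(=O)N1I
Why: Electrophilic aromatic iodination can only strike C6, the last free ring carbon, which is flanked by two hydroxyls, and the electron-poor tigloyl alkene does not compete.

**Step 5**
Reactants: 8 racemic lavandulol
Product: 9 (S)-lavandulol
Conditions: Novozym 435 (immobilised Candida antarctica lipase B), vinyl acetate, MTBE, 30 °C, run to about two-thirds conversion (chiral GC control); chromatography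
Reagents that add atoms: none
Why: In this lipase-catalysed kinetic resolution by transesterification the R alcohol is expected to be acylated faster, so running past half conversion should leave the S alcohol enriched even at a moderate selectivity factor; the stereocentre is selected, not made.

**Step 6**
Reactants: 9 (S)-lavandulol
Product: 10 (S)-lavandulyl iodide, (2S)-1-iodo-5-methyl-2-(prop-1-en-2-yl)hex-4-ene
Conditions: PPh3, imidazole, iodine, CH2Cl2, 0 °C
Reagents that add atoms: iodine, [I][I]
Why: The Appel reaction displaces the activated primary oxygen by iodide in an SN2 step at the CH2 group, so the neighbouring stereocentre and both alkenes stay untouched.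

**Step 7**
Reactants: 7 6-iodo-8-tigloyl lactone; 10 (S)-lavandulyl iodide
Product: 14 (4R)-5,7-dihydroxy-6-[(2R)-5-methyl-2-(prop-1-en-2-yl)hex-4-en-1-yl]-8-[(E)-2-methylbut-2-enoyl]-4-phenylchroman-2-one, via lavandulylzinc iodide 11 (not isolated), via silylated aryl iodide 12 (not isolated), via silylated coupling product 13 (not isolated)
Conditions: (a) 10, Zn dust (activated by BrCH2CH2Br, Me3SiCl), LiCl, THF, 35 °C; (b) 7, N,O-bis(trimethylsilyl)acetamide (2.5 equiv), THF, 40 °C, volatiles off; (c) a + b, Pd(OAc)2 (4 mol %), SPhos (8 mol %), THF, rt to 40 °C; (d) 10% aq citric acid, THF, 0 °C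
Reagents that add atoms: none
Why: In this Negishi coupling the primary alkylzinc iodide transmetalates to the arylpalladium species formed by oxidative addition at the carbon–iodine bond, the bulky biaryl phosphine favours reductive elimination over beta-hydride elimination, the stereocentre beta to zinc is not involved (its descriptor changes to R only through priorities), and the transient silyl ethers remove the acidic protons and keep O7 away from the tigloyl group.

**Step 8**
Reactants: 15 prenol (3-methylbut-2-en-1-ol)
Product: 16 tert-butyl prenyl carbonate
Conditions: Boc2O (1.2 equiv), Bu4NHSO4 (cat.), 30% aq NaOH, CH2Cl2, 0 °C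
Reagents that add atoms: di-tert-butyl dicarbonate, CC(C)(C)OC(=O)OC(=O)OC(C)(C)C
Why: Phase-transfer O-acylation of a primary allylic alcohol with Boc2O is a standard route to allylic tert-butyl carbonates.

**Step 9**
Reactants: 14 6-lavandulyl-8-tigloyl lactone; 16 tert-butyl prenyl carbonate
Product: 17 (4R,6S)-7-hydroxy-8-[(E)-2-methylbut-2-enoyl]-6-(3-methylbut-2-en-1-yl)-6-[(2R)-5-methyl-2-(prop-1-en-2-yl)hex-4-en-1-yl]-4-phenyl-3,4-dihydro-2H-chromene-2,5(6H)-dione (in target numbering: 8S quaternary carbon; C7 ketone; C8a enol; C4a tigloyl; O5 enol lactone)
Conditions: Pd2(dba)3·CHCl3 (2.5 mol %), trans-N,N'-bis(2-diphenylphosphinobenzoyl)cyclohexane-1,2-diamine (7.5 mol %, enantiomer that gives the required 8S configuration), 16 (1.2 equiv), degassed toluene, 0 °C; acid-washed silica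
Reagents that add atoms: none
Why: Proposed new method: ionisation of 16 by zerovalent palladium gives a cationic 1,1-dimethylallyl complex and tert-butoxide, which deprotonates the acidic acylphloroglucinol 14; the soft delocalised anion attacks the unsubstituted allyl terminus through C6, the only ring carbon that lies between two oxygens and carries no acyl group, O-prenyl ethers are re-ionised so that the dearomatised vinylogous acid is the sink, no free base or nucleophilic alcohol is left to close the enone or open the lactone, and the chiral pocket of the diphosphine, which meets a lactone flank and a tigloyl flank that differ strongly, should pick the ring face that makes the new quaternary carbon S; the closest known reactions are the palladium-catalysed dearomatising allylation of acylphloroglucinols with allylic carbonates, the asymmetric Tsuji–Trost allylic dearomatisation of 2-naphthols and the ligand-controlled linear prenylation of oxindoles.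

**Step 10**
Reactants: 17 C4a-tigloyl C8a-enol O5 lactone
Product: 19 ring-B-closed O5 enol lactone of the target (2R 3S 8S in chromane numbering; benzylic carbon R; lavandulyl carbon R), via ring-closed C3 enol 18 (not isolated)
Conditions: (−)-quinine (10 mol %), PhCl, 4 Å MS, 10 °C; filtration through acid-washed silica as soon as 17 is consumed
Reagents that add atoms: none
Why: The quinuclidine nitrogen of quinine takes the acidic C8a enol proton while the catalyst hydroxyl hydrogen-bonds to the tigloyl carbonyl, and inside this contact ion pair O8a adds to the enone beta carbon to form O1–C2, giving enol 18, which is then protonated at C3. The closest known reaction is the quinine-catalysed intramolecular oxa-Michael addition of ortho-tigloylphenols whose acyl group is likewise flanked by a lactone oxygen and the attacking hydroxyl, and the acid- or base-induced closure of 2-alkenoyl cyclic 1,3-diones to dihydropyranones shows that such enols are competent donors, although 17 is more acidic and less nucleophilic than a phenol. Ring B closes in the 6-endo-trig mode. C2 is set by the catalyst, which exposes one face of the enone and gives 2R with (−)-quinine in the phenol series, and C3 is set by kinetic proton delivery from the quinuclidinium ion to the face of 18 anti to the new C2 methyl, which places both methyls on the same side (2R,3S). The step needs regiocontrol, which the O5 lactone secures because O8a is the only free oxygen next to the tigloyl group and the lactone cannot migrate without an external nucleophile, and it needs kinetic control, which catalytic base, a dry aprotic solvent, low temperature and prompt removal of the catalyst should provide. The centres at C8, at the benzylic carbon and in the lavandulyl chain carry no acidic hydrogen and are not touched.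

**Step 11**
Reactants: 19 O5 enol lactone of the target
Product: 20 target, (3R)-3-[(2R,3S,8S)-5-hydroxy-2,3-dimethyl-8-(3-methylbut-2-en-1-yl)-8-[(2R)-5-methyl-2-(prop-1-en-2-yl)hex-4-en-1-yl]-4,7-dioxo-2,3-dihydrochromen-6-yl]-3-phenylpropanoic acid
Conditions: LiOH (2.5 equiv), THF/H2O (3:1), 0 °C, short contact; cold NaH2PO4/H3PO4 buffer (pH 4), EtOAc
Reagents that add atoms: water, O
Why: In this saponification the lactone is a vinylogous anhydride and should be attacked by hydroxide at its carbonyl far faster than C3 is deprotonated, ring A becomes an anion on opening, which lowers the acidity of H3 further, and the buffered quench frees the C5 enol and the acid without epimerisation or retro-Michael opening.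

**Compound list**

1 | phloroglucinol | Oc1cc(O)cc(O)c1 | starting material
2 | trans-cinnamaldehyde | O=C/C=C/c1ccccc1 | starting material
3 | (4R)-5,7-dihydroxy-4-phenylchroman-2-one | Oc1cc(O)c2c(c1)OC(=O)C[C@@H]2c1ccccc1 | intermediate
4 | tiglic acid | C/C=C(\C)C(=O)O | starting material
5 | tigloyl chloride | C/C=C(\C)C(=O)Cl | intermediate
6 | (4R)-5,7-dihydroxy-8-tigloyl-4-phenylchroman-2-one | C/C=C(\C)C(=O)c1c(O)cc(O)c2c1OC(=O)C[C@@H]2c1ccccc1 | intermediate
7 | (4R)-5,7-dihydroxy-6-iodo-8-tigloyl-4-phenylchroman-2-one | C/C=C(\C)C(=O)c1c(O)c(I)c(O)c2c1OC(=O)C[C@@H]2c1ccccc1 | intermediate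
8 | racemic lavandulol | C=C(C)C(CO)CC=C(C)C | starting material
9 | (S)-lavandulol | C=C(C)[C@H](CC=C(C)C)CO | intermediate
10 | (S)-lavandulyl iodide | C=C(C)[C@H](CC=C(C)C)CI | intermediate
11 | lavandulylzinc iodide (configuration of 10 kept) | C=C(C)[C@H](CC=C(C)C)C[Zn]I | intermediate
12 | 5,7-bis(trimethylsilyl) ether of 7 | C/C=C(\C)C(=O)c1c(O[Si](C)(C)C)c(I)c(O[Si](C)(C)C)c2c1OC(=O)C[C@@H]2c1ccccc1 | intermediate
13 | 5,7-bis(trimethylsilyl) ether of 14 | C=C(C)[C@H](CC=C(C)C)Cc1c(O[Si](C)(C)C)c2c(OC(=O)C[C@@H]2c2ccccc2)c(C(=O)/C(C)=C/C)c1O[Si](C)(C)C | intermediate
14 | (4R)-5,7-dihydroxy-6-[(2R)-lavandulyl]-8-tigloyl-4-phenylchroman-2-one | C=C(C)[C@H](CC=C(C)C)Cc1c(O)c2c(OC(=O)C[C@@H]2c2ccccc2)c(C(=O)/C(C)=C/C)c1O | intermediate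
15 | prenol | CC(C)=CCO | starting material
16 | tert-butyl prenyl carbonate | CC(C)=CCOC(=O)OC(C)(C)C | intermediate
17 | key-step precursor: 8S dearomatised C4a-tigloyl C8a-enol with O5 enol lactone | C=C(C)[C@H](CC=C(C)C)C[C@]1(CC=C(C)C)C(=O)C4=C(OC(=O)C[C@@H]4c3ccccc3)C(C(=O)/C(C)=C/C)=C1O | intermediate
18 | ring-closed C3 enol (2R, 8S) | C=C(C)[C@H](CC=C(C)C)C[C@]1(CC=C(C)C)C(=O)C4=C(OC(=O)C[C@@H]4c3ccccc3)C2=C1O[C@H](C)C(C)=C2O | intermediate
19 | key-step product: O5 enol lactone of the target (2R,3S,8S) | C=C(C)[C@H](CC=C(C)C)C[C@]1(CC=C(C)C)C(=O)C4=C(OC(=O)C[C@@H]4c3ccccc3)C2=C1O[C@H](C)[C@H](C)C2=O | intermediate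
20 | CNP0150579.4 | C=C(C)[C@H](CC=C(C)C)C[C@]1(CC=C(C)C)C(=O)C([C@H](CC(=O)O)c2ccccc2)=C(O)C2=C1O[C@H](C)[C@H](C)C2=O | target

**Totals and risks**

Total step count: 11. Longest linear sequence: 7 (steps 1, 3, 4, 7, 9, 10, 11).

The three steps most likely to fail:

**Step 9 (bears the label).**
- The ligand may discriminate poorly between the two faces of the flat anion. O-prenylation may persist. The traces of alkoxide formed in each turnover may start an uncatalysed closure of the tigloyl enone.
- The fallback sets out from 14 and comes back at 17. It gives up catalyst control for a classical alkylative dearomatisation of an acylphloroglucinol.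
- Compound 14 is fully deprotonated with LiN(SiMe3)2 (2.1 equiv) in THF at −78 °C, so that no proton source is left to trap a ring-closed enolate. It is then alkylated with prenyl bromide and quenched into cold dilute acid.
- This should give 17 together with the C8 epimer of the precursor F1. The two are diastereomers because the benzylic and lavandulyl centres are already fixed, and they are separated by chromatography.

**Step 10 (key step).**
- The enolate of 17 is a weak nucleophile and a good leaving group. The addition may therefore be slow and reversible, with erosion of the C2 selectivity and drift of C3 to the trans isomer.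
- Slow acyl transfer from the activated lactone to the catalyst hydroxyl could also drain the catalyst.
- The fallback sets out from 14 and comes back at 19 by inverting the order of ring closure and dearomatisation.
- The ortho-tigloylphenol 14 is exactly the substrate class for which the quinine-catalysed closure is established. With (−)-quinine in chlorobenzene it should give the aromatic cis-2,3-dimethylchromanone lactone F2.
- The lithium phenolate of F2 (LiN(SiMe3)2, 1.0 equiv, toluene/THF, −78 °C) is C-alkylated with prenyl bromide at the lavandulyl-bearing ortho carbon, in the known ortho-allylative dearomatisation of substituted phenolates.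
- This gives 19 beside the C8 epimer of the ring-closed lactone F3, which is removed by chromatography. One equivalent of base and the low temperature should spare H3.

**Step 7.**
- Oxidative addition at a carbon–iodine bond flanked by two silyloxy groups may be slow. Beta-hydride elimination from the branched alkylpalladium species and protodeiodination may then take over.
- The fallback sets out from 6 and comes back at 17. It skips steps 4, 7 and 9 and exchanges the roles of the two alkyl groups.
- Neutral Tsuji–Trost C-prenylation of 6 with 16 and Pd(PPh3)4 in THF should give the 6-prenyl-8-tigloyl dihydrocoumarin F4.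
- The dianion of F4 (LiN(SiMe3)2, 2.1 equiv, THF) is alkylated at the prenyl-bearing carbon with lavandulyl iodide 10, a known though sluggish dearomatising alkylation of prenylated acylphloroglucinols.
- This gives 17 and again the C8 epimer of the precursor F1, which is separated by chromatography.

**Further compounds**

F1 | step 9 | C8 epimer of the precursor 17 (8R) | C=C(C)[C@H](CC=C(C)C)C[C@@]1(CC=C(C)C)C(=O)C4=C(OC(=O)C[C@@H]4c3ccccc3)C(C(=O)/C(C)=C/C)=C1O
F2 | step 10 | aromatic cis-2,3-dimethylchromanone lactone (2R,3S; 7-OH free; 8-lavandulyl) | C=C(C)[C@H](CC=C(C)C)Cc1c(O)c2c(OC(=O)C[C@@H]2c2ccccc2)c2c1O[C@H](C)[C@H](C)C2=O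
F3 | step 10 | C8 epimer of the ring-closed lactone 19 (8R) | C=C(C)[C@H](CC=C(C)C)C[C@@]1(CC=C(C)C)C(=O)C4=C(OC(=O)C[C@@H]4c3ccccc3)C2=C1O[C@H](C)[C@H](C)C2=O
F4 | step 7 | (4R)-5,7-dihydroxy-6-prenyl-8-tigloyl-4-phenylchroman-2-one | CC(C)=CCc1c(O)c2c(OC(=O)C[C@@H]2c2ccccc2)c(C(=O)/C(C)=C/C)c1O
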